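The ratio r of X to Q is the number to watch, and r = 1 is my zero: there the two products stand level and ln r is nil.

| flask | E | D | remark | time |
|---|---|---|---|---|
| autumn | 0.10 M | 0.10 M | the very flask that is asked about, followed so far |  |
| summer | 0.067 M | 0.10 M | run made earlier |  |
| flask | 0.10 M | 0.100 M |  | 25 min |

| run | time / min | X / % | Q / % | E / % |
|---|---|---|---|---|
| autumn | 0.833 | 5.1 | 12.3 | 27.4 |
| autumn | 1.50 | 9.3 | 23.8 | 10.1 |
| autumn | 2.50 | 15.0 | 31.7 | 2.1 |
| autumn | 3.00 | 17.3 | 34.1 | 1.2 |
| autumn | 4.00 | 22.1 | 34.3 | 0.1 |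
| autumn | 5.00 | 25.0 | 32.8 | 0 |
| summer | 1.33 | 9.0 | 21.0 | 12.7 |
| summer | 2.50 | 15.3 | 32.2 | 2.9 |
| summer | 4.00 | 20.7 | 34.0 | 0 |
| summer | 6.00 | 27.2 | 30.1 | 1.2 |
| summer | 10.0 | 35.1 | 23.4 | 0 |
| summer | 20.0 | 45.7 | 11.2 | 0.2 |

(each reading ± 0.5 percentage points)

1. ratio of X to Q at 25 s
2. ratio of X to Q at 3.0 min
3. ratio of X to Q at 25 min
4. which of X and Q there is more of at 25 min

- steps that have been proposed: Z -> J; E + D -> L; E -> Z; Z <-> X; Z -> G; Z <-> Q

I turn the settings one after the other. Charging less E should leave r alone if both products come down one first-order chain, and the readings agree with that: at 2.50 min the autumn run, with 0.10 M of E, reads 0.473, and the summer run, with 0.067 M, reads 0.475. D should remove E through E + D → L before Z forms, which thins X and Q alike, but no run so far varies D, so this stays a reckoning. Time moves r. In the summer run Q leads early and X late, the pattern of kinetic against thermodynamic control, and r climbs to 4.08 at 20.0 min.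

The summer readings at 10.0 min and 20.0 min give 0.100 min⁻¹: this is the ratio clock σ, the gain in ln r per minute late in a run. The summer readings at 6.00 min and 10.0 min cross level near t₀ = 6.80 min, so counting from my zero, my estimate r = exp(σ(t − t₀)) gives 6.18 at 25 min, with X ahead. Counting from the last summer reading instead gives 6.73, so I commit to the range between these two figures. For the early times I take the autumn readings: 0.415 at 0.833 min, the nearest to 25 s, and 0.507 at 3.00 min.

The forecast says 0.4, 0.51 and 6.3, with X ahead, on the ground that “Q drains back through Z to X”. Its late figure lies inside my range, above my first.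

The flask gives 0.374, 0.540 and 6.11, with X ahead at 49.8% against 8.14% of Q. Its late ratio lies below my first figure, so outside my range.

    Z → J (k = 0.00103 s⁻¹)
    E + D → L (k = 0.0565 L mol⁻¹ s⁻¹)
    E → Z (k = 0.0208 s⁻¹)
    Z ⇌ X (K = 73.0, k = 0.00340 s⁻¹)
    Z → G (k = 2.30 × 10⁻⁴ s⁻¹)
    Z ⇌ Q (K = 2.00, k = 0.00949 s⁻¹)

Beside them stands J at 15.8% at 25.0 min, which r does not show. This flask is level at 6.87 min, and σ counted from there gives 6.13. The neighbour flask with 0.25 M of E, so 0.400 equiv of D, ends at 6.10; with σ I estimate that ratio to lie 18.1 min past its level point, which puts that point near 6.92 min.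

(Readings and results were computed with made-up constants; scatter was added.)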